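Carbocycle numbering: C1 (CHOAc), C2 (CH carrying the oxane), C3 (CH2), C4 (CHBr), C5 (CClMe), C6; oxane O1', C2'–C6'. Everything rests on cutting the ring bond C2–C3. The key step exploits that C2 lies alpha to C2' (drawn back to an ester carbon) and beta to the C1 oxygen, while C3 is allylic to a C4=C5 alkene that later takes Br and Cl. The dilithio dianion of an acyclic (Z)-allylic chloride beta-hydroxy ester closes the cyclohexene by intramolecular alkylation and sets C2 cis to the C1 oxygen through a lithium chelate. The ester then grows into the bromo-oxane.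

Key step: step 5

Assumption: on heating, the trans-diaxial bromochloride 23 is taken to rearrange to its trans-diequatorial partner 24 (tertiary C–Cl, secondary C–Br), as related vicinal dihalocyclohexanes do.

Step 1
Reactants: 1 but-2-yn-1-ol
Product: 3 (Z)-3-iodobut-2-en-1-ol, via cyclic alkenylalanate 2 (not isolated)
Conditions: NaAlH2(OCH2CH2OMe)2 (Red-Al), THF, 0 °C to rt; then I2, −78 °C to 0 °C
Reagents that add atoms: iodine, II
Why: Hydroxyl-directed trans-hydroalumination of the propargylic alcohol puts aluminium on C3 in the cyclic alanate 2 and iodinolysis with retention gives the Z vinyl iodide, which fixes the alkene geometry that the ring closure needs.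

Step 2
Reactants: 4 ethyl (S)-4-chloro-3-hydroxybutanoate
Product: 5 ethyl 2-[(2S)-oxiran-2-yl]acetate
Conditions: Ag2O, MeCN, 50 °C, dark
Reagents that add atoms: none
Why: Ag2O promotes the intramolecular Williamson etherification of the chlorohydrin without a soluble base that would eliminate to the 4-hydroxycrotonate, and the stereocentre is not involved.

Step 3
Reactants: 3 (Z)-3-iodobut-2-en-1-ol; 5 ethyl 2-[(2S)-oxiran-2-yl]acetate
Product: 7 ethyl (3R,5Z)-3,7-dihydroxy-5-methylhept-5-enoate, via alkenylmagnesium alkoxide 6 (not isolated)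
Conditions: 3, MeMgCl (1.0 equiv), THF, −20 °C; i-PrMgCl·LiCl (1.1 equiv), 0 °C; CuI (10 mol%), then 5, −40 °C to −20 °C
Reagents that add atoms: none
Why: After deprotonation of the hydroxyl group, iodine–magnesium exchange gives the alkenyl Grignard reagent 6 with retention of geometry, and its copper-catalysed SN2 opening of the epoxide at the terminal carbon (cuprate epoxide opening) leaves the carbinol centre untouched, now 3R.

Step 4
Reactants: 7 ethyl (3R,5Z)-3,7-dihydroxy-5-methylhept-5-enoate
Product: 8 ethyl (3R,5Z)-7-chloro-3-hydroxy-5-methylhept-5-enoate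
Conditions: PPh3 (1.05 equiv), CCl4, CH2Cl2, 0 °C
Reagents that add atoms: tetrachloromethane, ClC(Cl)(Cl)Cl
Why: The Appel reaction converts the unhindered primary allylic alcohol much faster than the secondary one and substitutes by SN2 without allylic transposition, so the Z geometry and the 3R centre are kept.

Step 5
Reactants: 8 ethyl (3R,5Z)-7-chloro-3-hydroxy-5-methylhept-5-enoate
Product: 10 ethyl (1S,6R)-6-hydroxy-4-methylcyclohex-3-ene-1-carboxylate, via dilithium dianion 9 (not isolated)
Conditions: LiN(iPr)2 (2.2 equiv), THF, −78 °C to −10 °C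
Reagents that add atoms: none
Why: LiN(iPr)2 removes the hydroxyl proton and one alpha hydrogen of the ester to give the lithium-bridged alkoxide/(Z)-enolate 9, whose alpha carbon displaces the allylic chloride intramolecularly and so forges the C2–C3 bond of the carbocycle. The closest known reaction type is the Fráter–Seebach alkylation of beta-hydroxy ester dianions, run here as an intramolecular enolate SN2 alkylation. The cyclohexene closes in the 6-exo-tet mode (enolate double bond and leaving group both outside the new ring), which only the Z alkene allows because it holds C3 and C6 on the same side. The one new stereocentre (C2) is controlled by the O–Li–O chelate: the chain carbon C6 must stand pseudoaxial on the chelate ring, the electrophile reaches the enolate face syn to it, and the carboxyl carbon therefore ends cis to the C1 oxygen (1S,6R in 10). The step needs C- over O-alkylation and substitution over 1,4-elimination; the lithium alkoxide is a far weaker nucleophile than the enolate carbon, an SN2' closure would give a four-membered ring, and the low temperature holds back elimination.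

Step 6
Reactants: 10 ethyl (1S,6R)-6-hydroxy-4-methylcyclohex-3-ene-1-carboxylate
Product: 11 ethyl (1S,6R)-6-[(tert-butyldimethylsilyl)oxy]-4-methylcyclohex-3-ene-1-carboxylate
Conditions: TBSOTf, 2,6-lutidine, CH2Cl2, −40 °C
Reagents that add atoms: tert-butyldimethylsilyl trifluoromethanesulfonate, CC(C)(C)[Si](C)(C)OS(=O)(=O)C(F)(F)F
Why: Silyl ether formation with the silyl triflate and a hindered base caps the secondary alcohol without retro-aldol cleavage or epimerisation and gives a non-chelating, non-participating group for the later additions and the epoxide opening.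

Step 7
Reactants: 11 ethyl (1S,6R)-6-[(tert-butyldimethylsilyl)oxy]-4-methylcyclohex-3-ene-1-carboxylate
Product: 12 (1S,6R)-6-[(tert-butyldimethylsilyl)oxy]-N-methoxy-N,4-dimethylcyclohex-3-ene-1-carboxamide
Conditions: MeNH(OMe)·HCl, i-PrMgCl, THF, −20 °C to 0 °C
Reagents that add atoms: N,O-dimethylhydroxylamine hydrochloride, CNOC.Cl
Why: The chloromagnesium amide of N,O-dimethylhydroxylamine aminolyses the ester directly (Weinreb amide formation) at low temperature, where the alpha stereocentre is not epimerised and the beta silyloxy group is not eliminated.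

Step 8
Reactants: 12 (1S,6R)-6-[(tert-butyldimethylsilyl)oxy]-N-methoxy-N,4-dimethylcyclohex-3-ene-1-carboxamide
Product: 13 (1S,3S,4R,6R)-4-[(tert-butyldimethylsilyl)oxy]-N-methoxy-N,6-dimethyl-7-oxabicyclo[4.1.0]heptane-3-carboxamide
Conditions: mCPBA, NaHCO3, CH2Cl2, 0 °C
Reagents that add atoms: 3-chloroperoxybenzoic acid, OOC(=O)c1cccc(Cl)c1
Why: Prilezhaev epoxidation of the trisubstituted alkene takes place on the face opposite to the two cis substituents (silyloxy and amide), which sets both epoxide carbons (4S,5R in target numbering), and the epoxide masks the ring alkene during the later bromoetherification.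

Step 9
Reactants: 13 (1S,3S,4R,6R)-4-[(tert-butyldimethylsilyl)oxy]-N-methoxy-N,6-dimethyl-7-oxabicyclo[4.1.0]heptane-3-carboxamide; 14 5-bromo-2-methylpent-2-ene
Product: 16 1-[(1S,3S,4R,6R)-4-[(tert-butyldimethylsilyl)oxy]-6-methyl-7-oxabicyclo[4.1.0]heptan-3-yl]-5-methylhex-4-en-1-one, via Grignard reagent 15 (not isolated)
Conditions: 14, Mg, THF, rt; then 13, THF, −20 °C to 0 °C
Reagents that add atoms: none
Why: The Grignard reagent 15 adds once to the Weinreb amide because the chelated tetrahedral intermediate survives until work-up (Weinreb ketone synthesis), while the hindered trisubstituted epoxide is inert at this temperature.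

Step 10
Reactants: 16 1-[(1S,3S,4R,6R)-4-[(tert-butyldimethylsilyl)oxy]-6-methyl-7-oxabicyclo[4.1.0]heptan-3-yl]-5-methylhex-4-en-1-one
Product: 18 (2S)-1-[(1S,3S,4R,6R)-4-[(tert-butyldimethylsilyl)oxy]-6-methyl-7-oxabicyclo[4.1.0]heptan-3-yl]-2-hydroxy-5-methylhex-4-en-1-one, via sodium enolate 17 (not isolated)
Conditions: NaN(SiMe3)2, THF, −78 °C; then (camphorsulfonyl)oxaziridine (the antipode that furnishes (2S)-18), −78 °C
Reagents that add atoms: (camphorsulfonyl)oxaziridine (the SMILES omits its configuration), CC1(C)C2CCC13CS(=O)(=O)N4C3(C2)O4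
Why: Kinetic deprotonation takes the unhindered methylene and not the ring methine, and the (Z)-sodium enolate 17 is hydroxylated by the chiral N-sulfonyloxaziridine under reagent control (Davis enolate oxidation), which is expected to deliver the 3'S carbinol.

Step 11
Reactants: 18 (2S)-1-[(1S,3S,4R,6R)-4-[(tert-butyldimethylsilyl)oxy]-6-methyl-7-oxabicyclo[4.1.0]heptan-3-yl]-2-hydroxy-5-methylhex-4-en-1-one
Product: 19 (2S)-1-[(1S,3S,4R,6R)-4-[(tert-butyldimethylsilyl)oxy]-6-methyl-7-oxabicyclo[4.1.0]heptan-3-yl]-5-methyl-2-[(triisopropylsilyl)oxy]hex-4-en-1-one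
Conditions: TIPSOTf, 2,6-lutidine, CH2Cl2, −40 °C to 0 °C
Reagents that add atoms: triisopropylsilyl trifluoromethanesulfonate, CC(C)[Si](C(C)C)(C(C)C)OS(=O)(=O)C(F)(F)F
Why: Silyl ether formation with the bulky triisopropylsilyl group protects the alpha hydroxyl without enolising the ketone and gives a non-chelating neighbour for a Felkin–Anh addition.

Step 12
Reactants: 19 (2S)-1-[(1S,3S,4R,6R)-4-[(tert-butyldimethylsilyl)oxy]-6-methyl-7-oxabicyclo[4.1.0]heptan-3-yl]-5-methyl-2-[(triisopropylsilyl)oxy]hex-4-en-1-one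
Product: 20 (2S,3S)-2-[(1S,3S,4R,6R)-4-[(tert-butyldimethylsilyl)oxy]-6-methyl-7-oxabicyclo[4.1.0]heptan-3-yl]-6-methyl-3-[(triisopropylsilyl)oxy]hept-5-en-2-ol
Conditions: MeLi, CeCl3, THF, −78 °C, cold quench
Reagents that add atoms: methyllithium, [Li]C
Why: 1,2-Addition of the weakly basic organocerium reagent to the ketone follows the Felkin–Anh model at both alpha stereocentres, methyl entering anti to the C1-bearing ring bond on one side and anti to the C–OSi bond on the other (matched case, no chelation), which sets C2' as S.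

Step 13
Reactants: 20 (2S,3S)-2-[(1S,3S,4R,6R)-4-[(tert-butyldimethylsilyl)oxy]-6-methyl-7-oxabicyclo[4.1.0]heptan-3-yl]-6-methyl-3-[(triisopropylsilyl)oxy]hept-5-en-2-ol
Product: 21 (2S,3S,5S)-5-bromo-2-[(1S,3S,4R,6R)-4-[(tert-butyldimethylsilyl)oxy]-6-methyl-7-oxabicyclo[4.1.0]heptan-3-yl]-2,6,6-trimethyl-3-[(triisopropylsilyl)oxy]oxane
Conditions: NBS, NaHCO3, CH2Cl2, 0 °C, dark
Reagents that add atoms: N-bromosuccinimide, O=C1CCC(=O)N1Br
Why: In this bromoetherification the tertiary hydroxyl opens the bromonium ion at its dimethyl-substituted carbon (6-endo, Markovnikov) through a chair in which the carbocycle is equatorial on C2' and anti addition leaves bromine equatorial, which sets C5' as S.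

Step 14
Reactants: 21 (2S,3S,5S)-5-bromo-2-[(1S,3S,4R,6R)-4-[(tert-butyldimethylsilyl)oxy]-6-methyl-7-oxabicyclo[4.1.0]heptan-3-yl]-2,6,6-trimethyl-3-[(triisopropylsilyl)oxy]oxane
Product: 22 bromohydrin (target numbering: carbocycle 1R,2S,4S,5S with 1-OTBS, axial 4-OH, axial 5-Br, 5-Me; oxane 2'S,3'S,5'S with 3'-OTIPS)
Conditions: HBr (1.1 equiv, in Et2O), CH2Cl2, −60 °C
Reagents that add atoms: hydrogen bromide, Br
Why: Acid-mediated epoxide opening obeys the Fürst–Plattner rule and Markovnikov control together, so bromide attacks the tertiary carbon C5 anti to the oxygen and gives the trans-diaxial bromohydrin (inversion at C5, C4 unchanged).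

Step 15
Reactants: 22 bromohydrin (carbocycle 1R,2S,4S,5S; 4-OH, 5-Br)
Product: 24 silyl-protected bromochloride (target numbering: carbocycle 1R,2S,4R,5R with 1-OTBS 4-Br 5-Cl 5-Me; oxane 2'S,3'S,5'S with 3'-OTIPS), via trans-diaxial bromochloride 23 (not isolated)
Conditions: SOCl2, pyridine, CH2Cl2, −20 °C to 0 °C; then toluene, 80 °C
Reagents that add atoms: thionyl chloride, O=S(Cl)Cl
Why: Ionisation of the chlorosulfite is assisted by the antiperiplanar bromine (neighbouring-group participation), chloride opens the bromonium ion at C4 in the trans-diaxial sense to give 23 with net retention, and heating then effects the 1,2-dihalide interchange (trans-diaxial to trans-diequatorial rearrangement) in which bromine moves to C4 and chlorine to C5 each on its own face, giving 4R and 5R.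

Step 16
Reactants: 24 silyl-protected bromochloride
Product: 25 C1 alcohol (carbocycle 1R,2S,4R,5R with free 1-OH; 3'-OTIPS retained)
Conditions: HF·pyridine, pyridine, THF, 0 °C
Reagents that add atoms: none
Why: Fluoride-induced desilylation cleaves the tert-butyldimethylsilyl ether much faster than the triisopropylsilyl ether on the neopentyl-type C3' oxygen, and buffered HF leaves the acid-stable halides untouched.

Step 17
Reactants: 25 C1 alcohol
Product: 26 C1 acetate (3'-OTIPS retained)
Conditions: Ac2O, DMAP, pyridine, CH2Cl2, rt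
Reagents that add atoms: acetic anhydride, CC(=O)OC(C)=O
Why: DMAP-catalysed acylation (esterification) of the axial secondary alcohol does not break the C–O bond, so C1 keeps its configuration.

Step 18
Reactants: 26 C1 acetate
Product: 27 (1R,2S,4R,5R)-4-bromo-2-[(2S,3S,5S)-5-bromo-3-hydroxy-2,6,6-trimethyloxan-2-yl]-5-chloro-5-methylcyclohexyl acetate (CNP0251357.1)
Conditions: HF·pyridine, THF, rt to 40 °C
Reagents that add atoms: none
Why: Acidic fluoride desilylation removes the last silyl ether without hydrolysing or migrating the acetate and without base that could eliminate HBr or HCl.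

Compound list
1 | but-2-yn-1-ol | CC#CCO | starting material
2 | sodium 2,2-bis(2-methoxyethoxy)-3-methyl-2,5-dihydro-1,2-oxaaluminol-2-uide (cyclic alkenylalanate) | CC1=CCO[Al-]1(OCCOC)OCCOC.[Na+] | intermediate
3 | (Z)-3-iodobut-2-en-1-ol | C/C(I)=C/CO | intermediate
4 | ethyl (S)-4-chloro-3-hydroxybutanoate | CCOC(=O)C[C@H](O)CCl | starting material
5 | ethyl 2-[(2S)-oxiran-2-yl]acetate | CCOC(=O)C[C@H]1CO1 | intermediate
6 | chloromagnesium (Z)-3-(chloromagnesio)but-2-en-1-olate | C/C([Mg]Cl)=C/CO[Mg]Cl | intermediate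
7 | ethyl (3R,5Z)-3,7-dihydroxy-5-methylhept-5-enoate | CCOC(=O)C[C@H](O)C/C(C)=C\CO | intermediate
8 | ethyl (3R,5Z)-7-chloro-3-hydroxy-5-methylhept-5-enoate | CCOC(=O)C[C@H](O)C/C(C)=C\CCl | intermediate
9 | dilithium alkoxide/(Z)-enolate of 8 | CCO/C([O-])=C/[C@H]([O-])C/C(C)=C\CCl.[Li+].[Li+] | intermediate
10 | ethyl (1S,6R)-6-hydroxy-4-methylcyclohex-3-ene-1-carboxylate | O[C@@H]1CC(C)=CC[C@@H]1C(=O)OCC | intermediate
11 | ethyl (1S,6R)-6-[(tert-butyldimethylsilyl)oxy]-4-methylcyclohex-3-ene-1-carboxylate | CC(C)(C)[Si](C)(C)O[C@@H]1CC(C)=CC[C@@H]1C(=O)OCC | intermediate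
12 | (1S,6R)-6-[(tert-butyldimethylsilyl)oxy]-N-methoxy-N,4-dimethylcyclohex-3-ene-1-carboxamide | CC(C)(C)[Si](C)(C)O[C@@H]1CC(C)=CC[C@@H]1C(=O)N(C)OC | intermediate
13 | (1S,3S,4R,6R)-4-[(tert-butyldimethylsilyl)oxy]-N-methoxy-N,6-dimethyl-7-oxabicyclo[4.1.0]heptane-3-carboxamide | CC(C)(C)[Si](C)(C)O[C@@H]1C[C@@]2(C)O[C@H]2C[C@@H]1C(=O)N(C)OC | intermediate
14 | 5-bromo-2-methylpent-2-ene | CC(C)=CCCBr | starting material
15 | (4-methylpent-3-en-1-yl)magnesium bromide | CC(C)=CCC[Mg]Br | intermediate
16 | 1-[(1S,3S,4R,6R)-4-[(tert-butyldimethylsilyl)oxy]-6-methyl-7-oxabicyclo[4.1.0]heptan-3-yl]-5-methylhex-4-en-1-one | CC(C)(C)[Si](C)(C)O[C@@H]1C[C@@]2(C)O[C@H]2C[C@@H]1C(=O)CCC=C(C)C | intermediate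
17 | sodium (Z)-enolate of 16 | CC(C)(C)[Si](C)(C)O[C@@H]1C[C@@]2(C)O[C@H]2C[C@@H]1/C([O-])=C/CC=C(C)C.[Na+] | intermediate
18 | (2S)-1-[(1S,3S,4R,6R)-4-[(tert-butyldimethylsilyl)oxy]-6-methyl-7-oxabicyclo[4.1.0]heptan-3-yl]-2-hydroxy-5-methylhex-4-en-1-one | CC(C)(C)[Si](C)(C)O[C@@H]1C[C@@]2(C)O[C@H]2C[C@@H]1C(=O)[C@@H](O)CC=C(C)C | intermediate
19 | (2S)-1-[(1S,3S,4R,6R)-4-[(tert-butyldimethylsilyl)oxy]-6-methyl-7-oxabicyclo[4.1.0]heptan-3-yl]-5-methyl-2-[(triisopropylsilyl)oxy]hex-4-en-1-one | CC(C)(C)[Si](C)(C)O[C@@H]1C[C@@]2(C)O[C@H]2C[C@@H]1C(=O)[C@@H](O[Si](C(C)C)(C(C)C)C(C)C)CC=C(C)C | intermediate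
20 | (2S,3S)-2-[(1S,3S,4R,6R)-4-[(tert-butyldimethylsilyl)oxy]-6-methyl-7-oxabicyclo[4.1.0]heptan-3-yl]-6-methyl-3-[(triisopropylsilyl)oxy]hept-5-en-2-ol | CC(C)(C)[Si](C)(C)O[C@@H]1C[C@@]2(C)O[C@H]2C[C@@H]1[C@](C)(O)[C@@H](O[Si](C(C)C)(C(C)C)C(C)C)CC=C(C)C | intermediate
21 | (2S,3S,5S)-5-bromo-2-[(1S,3S,4R,6R)-4-[(tert-butyldimethylsilyl)oxy]-6-methyl-7-oxabicyclo[4.1.0]heptan-3-yl]-2,6,6-trimethyl-3-[(triisopropylsilyl)oxy]oxane | CC(C)(C)[Si](C)(C)O[C@@H]1C[C@@]2(C)O[C@H]2C[C@@H]1[C@]3(C)OC(C)(C)[C@@H](Br)C[C@@H]3O[Si](C(C)C)(C(C)C)C(C)C | intermediate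
22 | bromohydrin: carbocycle (target numbering) 1R,2S,4S,5S with 1-OTBS, 4-OH, 5-Br, 5-Me; oxane 2'S,3'S,5'S with 3'-OTIPS | CC(C)(C)[Si](C)(C)O[C@@H]1C[C@](C)(Br)[C@@H](O)C[C@@H]1[C@]2(C)OC(C)(C)[C@@H](Br)C[C@@H]2O[Si](C(C)C)(C(C)C)C(C)C | intermediate
23 | trans-diaxial bromochloride: carbocycle 1R,2S,4S,5S with 4-Cl, 5-Br, 5-Me, 1-OTBS; oxane as in 22 | CC(C)(C)[Si](C)(C)O[C@@H]1C[C@](C)(Br)[C@@H](Cl)C[C@@H]1[C@]2(C)OC(C)(C)[C@@H](Br)C[C@@H]2O[Si](C(C)C)(C(C)C)C(C)C | intermediate
24 | trans-diequatorial bromochloride: carbocycle 1R,2S,4R,5R with 4-Br, 5-Cl, 5-Me, 1-OTBS; oxane 2'S,3'S,5'S with 3'-OTIPS | CC(C)(C)[Si](C)(C)O[C@@H]1C[C@@](C)(Cl)[C@H](Br)C[C@@H]1[C@]2(C)OC(C)(C)[C@@H](Br)C[C@@H]2O[Si](C(C)C)(C(C)C)C(C)C | intermediate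
25 | C1 alcohol: as 24 with free 1-OH | O[C@@H]1C[C@@](C)(Cl)[C@H](Br)C[C@@H]1[C@]2(C)OC(C)(C)[C@@H](Br)C[C@@H]2O[Si](C(C)C)(C(C)C)C(C)C | intermediate
26 | C1 acetate: as 25 with 1-OAc, 3'-OTIPS | CC(=O)O[C@@H]1C[C@@](C)(Cl)[C@H](Br)C[C@@H]1[C@]2(C)OC(C)(C)[C@@H](Br)C[C@@H]2O[Si](C(C)C)(C(C)C)C(C)C | intermediate
27 | (1R,2S,4R,5R)-4-bromo-2-[(2S,3S,5S)-5-bromo-3-hydroxy-2,6,6-trimethyloxan-2-yl]-5-chloro-5-methylcyclohexyl acetate | CC(=O)O[C@@H]1C[C@@](C)(Cl)[C@H](Br)C[C@@H]1[C@]1(C)OC(C)(C)[C@@H](Br)C[C@@H]1O | target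

Total steps: 18. Longest linear sequence: 17 steps (step 1, then steps 3 to 18; step 2 is a one-step side branch).

Steps most likely to fail

Step 15. Chloride may open the bromonium ion at either carbon, the cation may lose a proton to give an allylic bromide, and the thermal halogen interchange may stop at an equilibrium mixture of 23 and 24. The fallback sets out from 21 and comes back at 24, and makes the tertiary C–Cl bond by protonation of an alkene instead of by activating an alcohol. Epoxide 21 is isomerised with diethylaluminium 2,2,6,6-tetramethylpiperidide (Et2AlNC9H18, toluene, 0 °C) to the exocyclic allylic alcohol F3 (C5 methylene, axial 4-OH). Appel bromination (PPh3, CBr4, CH2Cl2) with inversion gives the equatorial allylic bromide F4. Anhydrous HCl (CH2Cl2, −78 °C) then adds in the Markovnikov sense: the tertiary cation is bridged by the neighbouring bromine and collapses with chloride at C5 on the opposite face, which should give 24 under kinetic control.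

Step 5. The lithium alkoxide may alkylate on oxygen, HCl may be lost by 1,4-elimination, or the chelate may control the new centre only weakly. The fallback sets out from 8 and comes back at 10, forming the same C2–C3 bond through a soft enolate. Dess–Martin oxidation of 8 gives the beta-keto ester F1. K2CO3 in acetone closes the ring by C-alkylation to the cyclic beta-keto ester F2, whose alpha centre is configurationally labile. A ketoreductase chosen for the 6R carbinol (NADPH, glucose dehydrogenase recycling) then reduces F2 with dynamic kinetic resolution to the cis hydroxy ester 10.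

Step 12. The hindered ketone may be enolised, or the facial selectivity may be poor if the two Felkin preferences are weaker than expected. The fallback sets out from 18 and comes back at 20, and sets C2' by reagent control. Wittig methylenation of hydroxy ketone 18 (Ph3P=CH2, excess, THF) gives the allylic alcohol F5. Sharpless epoxidation (Ti(OiPr)4, L-(+)-diethyl tartrate, t-BuOOH, the matched pair for the 3'S carbinol) gives the epoxy alcohol F6. LiBHEt3 opens the oxirane at its CH2 to the diol F7, and TIPSOTf with 2,6-lutidine silylates the secondary hydroxyl to return 20.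

Further compounds
F1 | step 5 | ethyl (5Z)-7-chloro-5-methyl-3-oxohept-5-enoate | CCOC(=O)CC(=O)C/C(C)=C\CCl
F2 | step 5 | ethyl 4-methyl-6-oxocyclohex-3-ene-1-carboxylate (racemic, labile alpha centre) | CCOC(=O)C1CC=C(C)CC1=O
F3 | step 15 | exocyclic allylic alcohol from 21 (C5 methylene, axial 4-OH, silyl ethers and bromo-oxane unchanged) | CC(C)(C)[Si](C)(C)O[C@@H]1CC(=C)[C@@H](O)C[C@@H]1[C@]2(C)OC(C)(C)[C@@H](Br)C[C@@H]2O[Si](C(C)C)(C(C)C)C(C)C
F4 | step 15 | equatorial allylic bromide (C5 methylene, 4-Br inverted) | CC(C)(C)[Si](C)(C)O[C@@H]1CC(=C)[C@H](Br)C[C@@H]1[C@]2(C)OC(C)(C)[C@@H](Br)C[C@@H]2O[Si](C(C)C)(C(C)C)C(C)C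
F5 | step 12 | allylic alcohol, the C2' methylene analogue of 18 (3'S) | CC(C)(C)[Si](C)(C)O[C@@H]1C[C@@]2(C)O[C@H]2C[C@@H]1C(=C)[C@@H](O)CC=C(C)C
F6 | step 12 | erythro epoxy alcohol (2,2-disubstituted oxirane at C2', 3'S carbinol) | CC(C)(C)[Si](C)(C)O[C@@H]1C[C@@]2(C)O[C@H]2C[C@@H]1[C@@]3(CO3)[C@@H](O)CC=C(C)C
F7 | step 12 | (2'S,3'S)-diol, the desilylated form of 20 | CC(C)(C)[Si](C)(C)O[C@@H]1C[C@@]2(C)O[C@H]2C[C@@H]1[C@](C)(O)[C@@H](O)CC=C(C)C
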